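**Retrosynthetic overview**
1. Kuwanon W ⇒ removal of six MOM acetals from the exo [4+2] adduct (last step).
2. Cyclohexene ring with its three stereocentres ⇒ chiral-borate-promoted Diels–Alder reaction of a 2'-hydroxy pyranochalcone (dienophile) with an 8-dienyl-3-prenylflavone (diene).
3. Flavone ring C ⇒ key C–O ring closure (O1–C2): rhodium-catalysed oxidative annulation of a 3-bromosalicylaldehyde with an aryl prenyl alkyne, which also places the prenyl group at C3; the C8 bromide then takes the diene by Suzuki coupling.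
4. Chromene ring of the dienophile ⇒ oxa-6π C–O closure from 2,4-dihydroxyacetophenone and prenal, then Claisen–Schmidt condensation with the same protected aldehyde that feeds the alkyne.
5. Ring order in the forward direction: flavone ring C → chromene ring → cyclohexene ring.

Assumption: with the cyclohexene numbered C3'' (flavone-bearing), C4'' (aroyl-bearing) and C5'' (aryl-bearing), the given SMILES is the all-trans (3''S,4''S,5''R) isomer; the ligand's sense of induction is to be established on the first run.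

**Step 1**
Reactants: 1 2,4-dihydroxybenzaldehyde
Product: 2 2,4-bis(methoxymethoxy)benzaldehyde
Conditions: MOMCl (3 equiv), K2CO3 (4 equiv), acetone, reflux, 6 h
Reagents that add atoms: chloromethyl methyl ether, COCCl
Why: Williamson-type O-alkylation (MOM acetal formation) of both phenols, the chelated 2-OH needing the excess and heat; the acetals are inert to the base, copper, rhodium, palladium and boron chemistry that follows.

**Step 2**
Reactants: 2 2,4-bis(methoxymethoxy)benzaldehyde
Product: 3 1-ethynyl-2,4-bis(methoxymethoxy)benzene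
Conditions: dimethyl (1-diazo-2-oxopropyl)phosphonate (1.3 equiv), K2CO3 (2 equiv), MeOH, rt, 12 h
Reagents that add atoms: dimethyl (1-diazo-2-oxopropyl)phosphonate, COP(=O)(OC)C(=[N+]=[N-])C(C)=O
Why: Ohira–Bestmann variant of the Seyferth–Gilbert homologation: the diazomethylphosphonate anion formed in situ adds to the aldehyde and the alkylidene carbene rearranges to the terminal alkyne under conditions mild enough for the aryl acetals.

**Step 3**
Reactants: 3 1-ethynyl-2,4-bis(methoxymethoxy)benzene; 4 1-bromo-3-methylbut-2-ene (prenyl bromide)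
Product: 5 1-(5-methylhex-4-en-1-yn-1-yl)-2,4-bis(methoxymethoxy)benzene
Conditions: copper monoiodide CuI (10 mol %), K2CO3 (1.5 equiv), n-Bu4NI (10 mol %), DMF, rt, 16 h
Reagents that add atoms: none
Why: Copper acetylide allylation: the soft copper acetylide attacks the primary carbon of prenyl bromide (SN2 rather than SN2') to give the skipped 1,4-enyne.

**Step 4**
Reactants: 6 2,4,6-trihydroxybenzaldehyde
Product: 7 2-hydroxy-4,6-bis(methoxymethoxy)benzaldehyde
Conditions: MOMCl (2.2 equiv), K2CO3 (3 equiv), acetone, 0 °C to rt, 4 h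
Reagents that add atoms: chloromethyl methyl ether, COCCl
Why: Selective Williamson MOM protection: the 4-OH and one ortho-OH react, while the remaining ortho-OH is hydrogen-bonded to the aldehyde and stays free as the future ring oxygen.

**Step 5**
Reactants: 7 2-hydroxy-4,6-bis(methoxymethoxy)benzaldehyde
Product: 8 3-bromo-2-hydroxy-4,6-bis(methoxymethoxy)benzaldehyde
Conditions: NBS (1.02 equiv), i-Pr2NH (10 mol %), CH2Cl2, 0 °C, 1 h
Reagents that add atoms: N-bromosuccinimide, O=C1CCC(=O)N1Br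
Why: Amine-mediated electrophilic aromatic bromination directed ortho to the free phenol, which puts the halogen on the carbon that becomes C8 once the neighbouring phenol oxygen becomes O1.

**Step 6**
Reactants: 8 3-bromo-2-hydroxy-4,6-bis(methoxymethoxy)benzaldehyde; 5 1-(5-methylhex-4-en-1-yn-1-yl)-2,4-bis(methoxymethoxy)benzene
Product: 9 8-bromo-2-[2,4-bis(methoxymethoxy)phenyl]-5,7-bis(methoxymethoxy)-3-(3-methylbut-2-en-1-yl)-4H-chromen-4-one
Conditions: [RhCl(cod)]2 (2.5 mol %), 1,2,3,4-tetraphenylcyclopenta-1,3-diene (10 mol %), Cu(OAc)2·H2O (2.2 equiv), 5 (1.2 equiv), o-xylene, 120 °C, N2, 6 h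
Reagents that add atoms: none
Why: Proposed new method: phenoxide-directed rhodation of the aldehyde C–H bond gives a five-membered acyl rhodacycle of trivalent rhodium, the aryl–alkyl alkyne inserts with the metal on the aryl-bearing carbon and the acyl group on the carbon carrying the prenyl CH2, and C–O reductive elimination then forges the O1–C2 bond and closes ring C with the prenyl group already at C3, Cu(OAc)2 reoxidising monovalent rhodium; the closest known reaction is the rhodium-catalysed oxidative annulation of salicylaldehydes with diaryl or simple alkyl aryl alkynes to 2,3-disubstituted chromones, and new here are the skipped enyne partner (a propargylic–allylic CH2 and a trisubstituted olefin that must survive) and the ortho-bromo, acetal-protected polyphenolic aldehyde.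

**Step 7**
Reactants: 10 2-methylbut-1-en-3-yne
Product: 11 4,4,5,5-tetramethyl-2-[(1E)-3-methylbuta-1,3-dien-1-yl]-1,3,2-dioxaborolane
Conditions: pinacolborane (1.05 equiv), Cp2Zr(H)Cl (5 mol %), Et3N (10 mol %), neat, 60 °C, 16 h
Reagents that add atoms: pinacolborane, CC1(C)OBOC1(C)C
Why: Zirconocene-hydride-catalysed hydroboration of the terminal alkyne: syn, anti-Markovnikov B–H addition gives the E-dienylboronate and leaves the 1,1-disubstituted alkene alone.

**Step 8**
Reactants: 9 8-bromo-2-[2,4-bis(methoxymethoxy)phenyl]-5,7-bis(methoxymethoxy)-3-(3-methylbut-2-en-1-yl)-4H-chromen-4-one; 11 4,4,5,5-tetramethyl-2-[(1E)-3-methylbuta-1,3-dien-1-yl]-1,3,2-dioxaborolane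
Product: 12 2-[2,4-bis(methoxymethoxy)phenyl]-5,7-bis(methoxymethoxy)-8-[(1E)-3-methylbuta-1,3-dien-1-yl]-3-(3-methylbut-2-en-1-yl)-4H-chromen-4-one
Conditions: Pd(OAc)2 (5 mol %), SPhos (10 mol %), K3PO4 (3 equiv), 11 (1.5 equiv), toluene/H2O 10:1, 80 °C, 8 h
Reagents that add atoms: none
Why: Suzuki–Miyaura coupling: the electron-rich biaryl phosphine lets zerovalent palladium insert into the hindered C8–Br bond, and the E-alkenyl group transfers with retention while acetals and prenyl group are inert to aqueous phosphate.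

**Step 9**
Reactants: 13 1-(2,4-dihydroxyphenyl)ethan-1-one; 14 3-methylbut-2-enal
Product: 16 1-(5-hydroxy-2,2-dimethyl-2H-chromen-6-yl)ethan-1-one, via ortho-quinone methide 15 (not isolated)
Conditions: pyridine, 120 °C, sealed tube, 16 h
Reagents that add atoms: none
Why: Pyridine-mediated chromenylation: aldol-type C-alkylation at C3 between the two oxygens, dehydration to the ortho-quinone methide and oxa-6π electrocyclisation through the non-chelated 4-OH form the chromene C–O bond, the chelated 2-OH staying free.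

**Step 10**
Reactants: 16 1-(5-hydroxy-2,2-dimethyl-2H-chromen-6-yl)ethan-1-one; 2 2,4-bis(methoxymethoxy)benzaldehyde
Product: 17 (2E)-3-[2,4-bis(methoxymethoxy)phenyl]-1-(5-hydroxy-2,2-dimethyl-2H-chromen-6-yl)prop-2-en-1-one
Conditions: KOH (50% aq.), EtOH, rt, 48 h
Reagents that add atoms: none
Why: Claisen–Schmidt condensation: the ketone enolate adds to the non-enolisable aldehyde and E1cB dehydration gives the E-enone, the chelated phenol remaining free for boron binding.

**Step 11**
Reactants: 17 (2E)-3-[2,4-bis(methoxymethoxy)phenyl]-1-(5-hydroxy-2,2-dimethyl-2H-chromen-6-yl)prop-2-en-1-one; 12 2-[2,4-bis(methoxymethoxy)phenyl]-5,7-bis(methoxymethoxy)-8-[(1E)-3-methylbuta-1,3-dien-1-yl]-3-(3-methylbut-2-en-1-yl)-4H-chromen-4-one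
Product: 18 2-[2,4-bis(methoxymethoxy)phenyl]-8-[(1S,5R,6S)-5-[2,4-bis(methoxymethoxy)phenyl]-6-(5-hydroxy-2,2-dimethyl-2H-chromene-6-carbonyl)-3-methylcyclohex-2-en-1-yl]-5,7-bis(methoxymethoxy)-3-(3-methylbut-2-en-1-yl)-4H-chromen-4-one
Conditions: VANOL (1.5 equiv, whichever enantiomer leads to the 3''S,4''S,5''R series), BH3·THF (1.5 equiv), AcOH (1.5 equiv), THF, rt, 1 h, evaporate; then 17 (1.2 equiv), 12 (1.0 equiv), 5 Å MS, PhCF3, 50 °C, 48 h; aq. NaHCO3 work-up, chromatography
Reagents that add atoms: none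
Why: Asymmetric Diels–Alder reaction: the 2'-hydroxychalcone binds the chiral borate through phenoxide and carbonyl oxygen, which activates the enone and shields one face; the E-enone fixes the C4''/C5'' trans relation, the exo transition state puts the flavone at C3'' trans to the aroyl group, the ligand sets the absolute sense (3''S,4''S,5''R), and the minor endo isomer is removed by chromatography.

**Step 12**
Reactants: 18 hexakis-MOM ether of kuwanon W (product of step 11)
Product: 20 kuwanon W, via hexakis(trimethylsilyl) ether 19 (not isolated)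
Conditions: TMSOTf (15 equiv), 2,2'-bipyridyl (20 equiv), CH3CN, 0 °C to rt, 3 h; then H2O, rt, 2 h
Reagents that add atoms: trimethylsilyl trifluoromethanesulfonate, C[Si](C)(C)OS(=O)(=O)C(F)(F)F (its silyl groups stay in 19 only; 20 gains hydrogen only)
Why: Silyl triflate–bipyridyl acetal cleavage: the buffered silyl triflate turns each aryl MOM acetal into an aryl silyl ether and an N-(methoxymethyl)pyridinium salt without free Brønsted acid, and water then hydrolyses the silyl ethers, so the prenyl, chromene and cyclohexene olefins and the three stereocentres are untouched.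

**Compound list**
1 | 2,4-dihydroxybenzaldehyde | O=Cc1ccc(O)cc1O | starting material
2 | 2,4-bis(methoxymethoxy)benzaldehyde | O=Cc1ccc(OCOC)cc1OCOC | intermediate
3 | 1-ethynyl-2,4-bis(methoxymethoxy)benzene | C#Cc1ccc(OCOC)cc1OCOC | intermediate
4 | 1-bromo-3-methylbut-2-ene (prenyl bromide) | CC(C)=CCBr | starting material
5 | 1-(5-methylhex-4-en-1-yn-1-yl)-2,4-bis(methoxymethoxy)benzene | CC(C)=CCC#Cc1ccc(OCOC)cc1OCOC | intermediate
6 | 2,4,6-trihydroxybenzaldehyde | O=Cc1c(O)cc(O)cc1O | starting material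
7 | 2-hydroxy-4,6-bis(methoxymethoxy)benzaldehyde | O=Cc1c(O)cc(OCOC)cc1OCOC | intermediate
8 | 3-bromo-2-hydroxy-4,6-bis(methoxymethoxy)benzaldehyde | O=Cc1c(O)c(Br)c(OCOC)cc1OCOC | intermediate
9 | 8-bromo-2-[2,4-bis(methoxymethoxy)phenyl]-5,7-bis(methoxymethoxy)-3-(3-methylbut-2-en-1-yl)-4H-chromen-4-one | CC(C)=CCc1c(-c2ccc(OCOC)cc2OCOC)oc2c(Br)c(OCOC)cc(OCOC)c2c1=O | intermediate
10 | 2-methylbut-1-en-3-yne | C=C(C)C#C | starting material
11 | 4,4,5,5-tetramethyl-2-[(1E)-3-methylbuta-1,3-dien-1-yl]-1,3,2-dioxaborolane | C=C(C)/C=C/B1OC(C)(C)C(C)(C)O1 | intermediate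
12 | 2-[2,4-bis(methoxymethoxy)phenyl]-5,7-bis(methoxymethoxy)-8-[(1E)-3-methylbuta-1,3-dien-1-yl]-3-(3-methylbut-2-en-1-yl)-4H-chromen-4-one | CC(C)=CCc1c(-c2ccc(OCOC)cc2OCOC)oc2c(/C=C/C(C)=C)c(OCOC)cc(OCOC)c2c1=O | intermediate
13 | 1-(2,4-dihydroxyphenyl)ethan-1-one | CC(=O)c1ccc(O)cc1O | starting material
14 | 3-methylbut-2-enal (prenal) | CC(C)=CC=O | starting material
15 | 4-acetyl-3-hydroxy-2-(3-methylbut-2-en-1-ylidene)cyclohexa-3,5-dien-1-one (ortho-quinone methide) | CC(=O)C1=C(O)C(=CC=C(C)C)C(=O)C=C1 | intermediate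
16 | 1-(5-hydroxy-2,2-dimethyl-2H-chromen-6-yl)ethan-1-one | CC(=O)c1ccc2c(c1O)C=CC(C)(C)O2 | intermediate
17 | (2E)-3-[2,4-bis(methoxymethoxy)phenyl]-1-(5-hydroxy-2,2-dimethyl-2H-chromen-6-yl)prop-2-en-1-one | COCOc1ccc(/C=C/C(=O)c2ccc3c(c2O)C=CC(C)(C)O3)c(OCOC)c1 | intermediate
18 | 2-[2,4-bis(methoxymethoxy)phenyl]-8-[(1S,5R,6S)-5-[2,4-bis(methoxymethoxy)phenyl]-6-(5-hydroxy-2,2-dimethyl-2H-chromene-6-carbonyl)-3-methylcyclohex-2-en-1-yl]-5,7-bis(methoxymethoxy)-3-(3-methylbut-2-en-1-yl)-4H-chromen-4-one (hexakis-MOM ether of kuwanon W) | CC(C)=CCc1c(-c2ccc(OCOC)cc2OCOC)oc2c([C@H]3C=C(C)C[C@@H](c4ccc(OCOC)cc4OCOC)[C@@H]3C(=O)c3ccc4c(c3O)C=CC(C)(C)O4)c(OCOC)cc(OCOC)c2c1=O | intermediate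
19 | hexakis(trimethylsilyl) ether of kuwanon W (the six former MOM oxygens silylated, chelated OH free) | CC(C)=CCc1c(-c2ccc(O[Si](C)(C)C)cc2O[Si](C)(C)C)oc2c([C@H]3C=C(C)C[C@@H](c4ccc(O[Si](C)(C)C)cc4O[Si](C)(C)C)[C@@H]3C(=O)c3ccc4c(c3O)C=CC(C)(C)O4)c(O[Si](C)(C)C)cc(O[Si](C)(C)C)c2c1=O | intermediate
20 | kuwanon W, 2-(2,4-dihydroxyphenyl)-8-[(1S,5R,6S)-5-(2,4-dihydroxyphenyl)-6-(5-hydroxy-2,2-dimethyl-2H-chromene-6-carbonyl)-3-methylcyclohex-2-en-1-yl]-5,7-dihydroxy-3-(3-methylbut-2-en-1-yl)-4H-chromen-4-one | CC(C)=CCc1c(-c2ccc(O)cc2O)oc2c([C@H]3C=C(C)C[C@@H](c4ccc(O)cc4O)[C@@H]3C(=O)c3ccc4c(c3O)C=CC(C)(C)O4)c(O)cc(O)c2c1=O | target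

**Totals**
Total step count: 12. Longest linear sequence: 7 steps (1, 2, 3, 6, 8, 11, 12).

**Three steps most likely to fail**

Step 6 (the proposed new annulation). Risks are reversed alkyne regiochemistry, isomerisation of the skipped enyne, or loss of bromide or acetal at 120 °C. The fallback uses known chemistry, sets out from 8 and 3 and comes back at 9. The lithium acetylide of 3 (n-BuLi, THF, −78 °C, 2.2 equiv to allow for the free phenol) adds to aldehyde 8 to give the racemic propargylic alcohol F1. MnO2 in CH2Cl2 oxidises it to the ortho-hydroxyaryl ynone F2. Et2NH in EtOH at 60 °C (enaminone formation, then 6-endo addition–elimination by the phenol) closes the 3-unsubstituted 8-bromoflavone F3. Lithiation at C3 with LiN(i-Pr)2 at −78 °C and alkylation with prenyl bromide 4 then gives 9.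

Step 11 (Diels–Alder). Risks are a poor exo/endo ratio, low enantiomeric excess, or a sluggish reaction with the hindered flavone diene. The fallback sets out from 12 and 17 and comes back at 18. The cycloaddition is run without chiral control (Ag/SiO2, silica-supported zerovalent silver nanoparticles, CH2Cl2, 50 °C, or simply toluene, 110 °C, sealed tube). The exo adduct is isolated as the racemate, that is 18 together with the mirror-image adduct ent-18 F4. The two are separated by preparative HPLC on an amylose tris(3,5-dimethylphenylcarbamate) phase, and 18 goes on to step 12.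

Step 12 (sixfold deprotection). Risks are attack of the silyl triflate on the flavone carbonyl or the enolisable ketone, or incomplete cleavage. Brønsted acids are not an option at this stage because they would cyclise phenols onto the cyclohexene and prenyl olefins. The fallback changes the end-game protecting groups to acetates before the diene exists; it sets out from 9 and 17 and comes back at 20. HCl in MeOH (50 °C) converts 9 into the free 8-bromo tetrahydroxyflavone F5, and Ac2O/pyridine gives the tetraacetate F6. Anhydrous Suzuki coupling with 11 (Pd(OAc)2, SPhos, anhydrous K3PO4, toluene, 80 °C) gives the diene tetraacetate F7. In parallel, HCl in MeOH (rt, dark) converts 17 into the free chalcone F8, and Ac2O (2.2 equiv)/Et3N at 0 °C gives the diacetate F9 with the chelated OH untouched. The same borate-promoted Diels–Alder reaction of F9 with F7 gives the hexaacetate adduct F10, and K2CO3 in MeOH at rt releases 20.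

**Further compounds**
F1 | step 6 | 2-bromo-6-{3-[2,4-bis(methoxymethoxy)phenyl]-1-hydroxyprop-2-yn-1-yl}-3,5-bis(methoxymethoxy)phenol (racemic) | OC(C#Cc1ccc(OCOC)cc1OCOC)c1c(O)c(Br)c(OCOC)cc1OCOC
F2 | step 6 | 1-[3-bromo-2-hydroxy-4,6-bis(methoxymethoxy)phenyl]-3-[2,4-bis(methoxymethoxy)phenyl]prop-2-yn-1-one | O=C(C#Cc1ccc(OCOC)cc1OCOC)c1c(O)c(Br)c(OCOC)cc1OCOC
F3 | step 6 | 8-bromo-2-[2,4-bis(methoxymethoxy)phenyl]-5,7-bis(methoxymethoxy)-4H-chromen-4-one | O=c1cc(-c2ccc(OCOC)cc2OCOC)oc2c(Br)c(OCOC)cc(OCOC)c12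
F4 | step 11 | ent-18, the (1R,5S,6R) mirror image of adduct 18 | CC(C)=CCc1c(-c2ccc(OCOC)cc2OCOC)oc2c([C@@H]3C=C(C)C[C@H](c4ccc(OCOC)cc4OCOC)[C@H]3C(=O)c3ccc4c(c3O)C=CC(C)(C)O4)c(OCOC)cc(OCOC)c2c1=O
F5 | step 12 | 8-bromo-2-(2,4-dihydroxyphenyl)-5,7-dihydroxy-3-(3-methylbut-2-en-1-yl)-4H-chromen-4-one | CC(C)=CCc1c(-c2ccc(O)cc2O)oc2c(Br)c(O)cc(O)c2c1=O
F6 | step 12 | 8-bromo-3-(3-methylbut-2-en-1-yl)-4-oxo-2-(2,4-diacetoxyphenyl)-4H-chromene-5,7-diyl diacetate | CC(C)=CCc1c(-c2ccc(OC(C)=O)cc2OC(C)=O)oc2c(Br)c(OC(C)=O)cc(OC(C)=O)c2c1=O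
F7 | step 12 | 8-[(1E)-3-methylbuta-1,3-dien-1-yl]-3-(3-methylbut-2-en-1-yl)-4-oxo-2-(2,4-diacetoxyphenyl)-4H-chromene-5,7-diyl diacetate | CC(C)=CCc1c(-c2ccc(OC(C)=O)cc2OC(C)=O)oc2c(/C=C/C(C)=C)c(OC(C)=O)cc(OC(C)=O)c2c1=O
F8 | step 12 | (2E)-3-(2,4-dihydroxyphenyl)-1-(5-hydroxy-2,2-dimethyl-2H-chromen-6-yl)prop-2-en-1-one | Oc1ccc(/C=C/C(=O)c2ccc3c(c2O)C=CC(C)(C)O3)c(O)c1
F9 | step 12 | 4-[(1E)-3-(5-hydroxy-2,2-dimethyl-2H-chromen-6-yl)-3-oxoprop-1-en-1-yl]-1,3-phenylene diacetate | CC(=O)Oc1ccc(/C=C/C(=O)c2ccc3c(c2O)C=CC(C)(C)O3)c(OC(C)=O)c1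
F10 | step 12 | kuwanon W hexaacetate, (1S,5R,6S) adduct with acetates on the six non-chelated phenols | CC(C)=CCc1c(-c2ccc(OC(C)=O)cc2OC(C)=O)oc2c([C@H]3C=C(C)C[C@@H](c4ccc(OC(C)=O)cc4OC(C)=O)[C@@H]3C(=O)c3ccc4c(c3O)C=CC(C)(C)O4)c(OC(C)=O)cc(OC(C)=O)c2c1=O
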